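**Plan**

- Numbering: ring C1 carries the alkenyl chain, C3 the free OH, C4 the methyl, C6 the isobutyrate; Cα is the alkene carbon bonded to C1. Retrosynthetic cuts in order: O3–CH2OCH3 (acetal protecting group), then C1–Cα together with the allylic CH2–O2CPh bond, then acyl–O6, C1–I and C6–O (back to a formyl carbon).
- Enabling feature: C1–Cα(=CH2)–CH2–O2CPh is a three-carbon chain with the benzene ring on its middle carbon and a benzoate on one end, i.e. propadiene arylated at the central carbon and oxygenated at a terminus. It can therefore be assembled on palladium from an aryl iodide, propadiene and benzoate through a 2-aryl π-allyl complex.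
- Forward: 4-hydroxy-3-methylbenzaldehyde → MOM ether at the future O3 → Baeyer–Villiger oxidation and methanolysis (CHO becomes the O6 hydroxyl) → iodination at C1 → isobutyrate at O6 → three-component coupling → MOM removal.
- No ring is formed; the benzene ring is bought and the whole three-carbon side chain with its benzoate is attached in one operation.
- Stereochemistry: nothing to set (no stereocentre, terminal alkene). The control needed is regiochemical: O3 and O6 are told apart by the starting aldehyde, C1 is selected by the free O6 hydroxyl during iodination, and the symmetric π-allyl gives a single constitutional isomer.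

Key step: step 5

Remark: the target is achiral, so all SMILES carry no stereo descriptors; 4-hydroxy-3-methylbenzaldehyde, propadiene (gas), benzoic acid and isobutyryl chloride are taken as commercial.

**Step 1**
Reactants: 1 4-hydroxy-3-methylbenzaldehyde
Product: 2 4-(methoxymethoxy)-3-methylbenzaldehyde
Conditions: MOMCl, i-Pr2NEt, CH2Cl2, 0 °C → rt
Reagents that add atoms: chloromethyl methyl ether (MOMCl), COCCl
Why: O-alkylation of the phenol (made more acidic by the para formyl group) with the α-chloro ether, a Williamson-type etherification used routinely for MOM protection, should be clean because the aldehyde is not enolisable and there is no other nucleophilic site.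

**Step 2**
Reactants: 2 4-(methoxymethoxy)-3-methylbenzaldehyde
Product: 4 4-(methoxymethoxy)-3-methylphenol, via 4-(methoxymethoxy)-3-methylphenyl formate 3 (not isolated)
Conditions: mCPBA, CH2Cl2, 0 °C → rt; aq. Na2S2O3/NaHCO3 wash; then K2CO3 (cat.), MeOH, rt
Reagents that add atoms: meta-chloroperoxybenzoic acid (mCPBA), OOC(=O)c1cccc(Cl)c1
Why: Baeyer–Villiger oxidation in its Dakin-type form: in the Criegee adduct the electron-rich 4-alkoxyaryl group migrates in preference to hydride to give the aryl formate, which base-catalysed transesterification with methanol cleaves to the phenol once excess peracid is quenched, the acetal being stable to both stages.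

**Step 3**
Reactants: 4 4-(methoxymethoxy)-3-methylphenol
Product: 5 2-iodo-4-(methoxymethoxy)-5-methylphenol
Conditions: NIS, MeCN, 0 °C → rt, dark
Reagents that add atoms: N-iodosuccinimide (NIS), O=C1CCC(=O)N1I
Why: Electrophilic aromatic iodination directed by the free hydroxyl, whose para position is occupied by the acetal oxygen: of its two ortho carbons the one para to methyl is open while the other is wedged between OH and CH3, so iodine should enter at the future C1.

**Step 4**
Reactants: 5 2-iodo-4-(methoxymethoxy)-5-methylphenol; 6 isobutyryl chloride
Product: 7 2-iodo-4-(methoxymethoxy)-5-methylphenyl 2-methylpropanoate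
Conditions: Et3N, DMAP (cat.), CH2Cl2, 0 °C → rt
Reagents that add atoms: none
Why: DMAP-catalysed O-acylation of the phenol with the acid chloride (nucleophilic acyl substitution) is routine even next to an ortho iodine, and neither the aryl iodide nor the acetal reacts.

**Step 5**
Reactants: 7 2-iodo-4-(methoxymethoxy)-5-methylphenyl 2-methylpropanoate; 8 propadiene; 9 benzoic acid
Product: 11 2-[5-(methoxymethoxy)-4-methyl-2-(2-methylpropanoyloxy)phenyl]prop-2-en-1-yl benzoate, via cesium benzoate 10 (not isolated)
Conditions: 9 (2.1 equiv), Cs2CO3 (1.0 equiv), 4 Å MS, DMF, rt; then 7, Pd(PPh3)4 (5 mol %), propadiene (1 bar, sealed Schlenk tube), 70 °C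
Reagents that add atoms: none
Why: Zerovalent palladium inserts into the C1–I bond, the resulting divalent arylpalladium iodide carbopalladates propadiene with the aryl group going to the central sp carbon (the only mode that gives an allyl rather than a vinyl palladium species), and the 2-aryl π-allyl palladium is attacked at a terminal carbon by benzoate in a Tsuji–Trost-type substitution that forms the CH2–O bond and returns zerovalent palladium. The closest known reaction type is the palladium-catalysed three-component coupling of aryl iodides, allenes and nucleophiles (amines, malonates, phenoxides, sulfinates, tethered carboxylates), and carboxylate capture of π-allyl palladium is familiar from allylic ester exchange; an external benzoate on propadiene is the same manifold with a weaker nucleophile, which is why PhCO2Cs is used in excess in DMF. No ring closes and no stereocentre is created. The selectivity needed is constitutional only: the two termini of the 2-aryl π-allyl are equivalent, so one isomer should result, and the allyl unit has no β-hydrogen, so no diene can arise by elimination. Benzoate is the only nucleophile present, so re-ionisation of the product by zerovalent palladium is degenerate, and its low basicity should leave the ortho isobutyrate and the acetal at O3 intact.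

**Step 6**
Reactants: 11 2-[5-(methoxymethoxy)-4-methyl-2-(2-methylpropanoyloxy)phenyl]prop-2-en-1-yl benzoate
Product: 12 2-[5-hydroxy-4-methyl-2-(2-methylpropanoyloxy)phenyl]prop-2-en-1-yl benzoate
Conditions: ZnBr2, n-PrSH, CH2Cl2, 0 °C → rt (minutes)
Reagents that add atoms: none
Why: Lewis-acid-assisted acetal cleavage: ZnBr2 activates the methoxymethyl ether and the thiol takes up the oxocarbenium fragment as an O,S-acetal, freeing the phenol within minutes under non-hydrolytic conditions that should leave the aryl isobutyrate, the allylic benzoate and the alkene untouched.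

**Compound list**

1 | 4-hydroxy-3-methylbenzaldehyde | Cc1cc(C=O)ccc1O | starting material
2 | 4-(methoxymethoxy)-3-methylbenzaldehyde | COCOc1ccc(C=O)cc1C | intermediate
3 | 4-(methoxymethoxy)-3-methylphenyl formate | COCOc1ccc(OC=O)cc1C | intermediate
4 | 4-(methoxymethoxy)-3-methylphenol | COCOc1ccc(O)cc1C | intermediate
5 | 2-iodo-4-(methoxymethoxy)-5-methylphenol | COCOc1cc(I)c(O)cc1C | intermediate
6 | isobutyryl chloride | CC(C)C(Cl)=O | starting material
7 | 2-iodo-4-(methoxymethoxy)-5-methylphenyl 2-methylpropanoate | CC(C)C(=O)Oc1cc(C)c(OCOC)cc1I | intermediate
8 | propadiene | C=C=C | starting material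
9 | benzoic acid | OC(=O)c1ccccc1 | starting material
10 | cesium benzoate | [Cs+].[O-]C(=O)c1ccccc1 | intermediate
11 | 2-[5-(methoxymethoxy)-4-methyl-2-(2-methylpropanoyloxy)phenyl]prop-2-en-1-yl benzoate | C=C(COC(=O)c1ccccc1)c1cc(OCOC)c(C)cc1OC(=O)C(C)C | intermediate
12 | 2-[5-hydroxy-4-methyl-2-(2-methylpropanoyloxy)phenyl]prop-2-en-1-yl benzoate | C=C(COC(=O)c1ccccc1)c1cc(O)c(C)cc1OC(=O)C(C)C | target

Total step count: 6. Longest linear sequence: 6 steps (1 → 12).

**Steps most likely to fail**

Step 5. Capture of the 2-aryl π-allyl palladium iodide by the weakly nucleophilic benzoate may be slow. A second propadiene could then insert (oligomers) or the catalyst could decay, and re-ionisation of the product would feed the same leak. Fallback, from 7: the C1–Cα bond would be made by Stille coupling with 2-(tributylstannyl)prop-2-en-1-ol (Pd(PPh3)4, CuI, DMF, 60 °C), giving 2-(3-hydroxyprop-1-en-2-yl)-4-(methoxymethoxy)-5-methylphenyl 2-methylpropanoate F1. This alcohol would be benzoylated without delay (benzoyl chloride, pyridine, DMAP cat., CH2Cl2, 0 °C) so that the isobutyryl group has no time to migrate to the primary hydroxyl. The sequence returns to the route at 11.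

Step 6. Activation may reach beyond the acetal: ionisation of the allylic benzoate, protonation of the 1,1-disubstituted alkene with participation of the neighbouring benzoate, or thiol-induced loss of the aryl ester. Fallback, from 7, which has neither alkene nor allylic ester:
- The acetal would be removed at that stage (ZnBr2, n-PrSH, CH2Cl2, 0 °C) to give 4-hydroxy-2-iodo-5-methylphenyl 2-methylpropanoate F2.
- The phenol would be silylated (TIPSOTf, 2,6-lutidine, CH2Cl2, 0 °C) to 2-iodo-5-methyl-4-[(triisopropylsilyl)oxy]phenyl 2-methylpropanoate F3.
- F3 would be coupled with 8 and cesium benzoate 10 exactly as in step 5, under strictly anhydrous conditions, to give 2-{4-methyl-2-(2-methylpropanoyloxy)-5-[(triisopropylsilyl)oxy]phenyl}prop-2-en-1-yl benzoate F4.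
- Fluoride cleavage of the silyl ether (HF·pyridine, THF, 0 °C → rt) involves no Lewis acid or thiol and comes back to the route at 12.

Step 3. Iodine may enter at the hindered ortho carbon or twice, and the electron-rich hydroquinone monoether may be oxidised towards the quinone with loss of the acetal. Fallback, from 4, replacing electrophilic substitution by directed ortho-metalation:
- Carbamoylation (Et2NCOCl, K2CO3, MeCN, reflux) would give 4-(methoxymethoxy)-3-methylphenyl N,N-diethylcarbamate F5.
- s-BuLi/TMEDA (THF, −78 °C) should lithiate the open position ortho to the carbamate, the stronger director, giving [2-(diethylcarbamoyloxy)-5-(methoxymethoxy)-4-methylphenyl]lithium F6 (not isolated).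
- Quenching with I2 would give 2-iodo-4-(methoxymethoxy)-5-methylphenyl N,N-diethylcarbamate F7.
- Hydrolysis of the carbamate (KOH, EtOH–H2O, reflux; acetal and aryl iodide are base-stable) returns to the route at 5.

**Further compounds**

F1 | step 5 | 2-(3-hydroxyprop-1-en-2-yl)-4-(methoxymethoxy)-5-methylphenyl 2-methylpropanoate | C=C(CO)c1cc(OCOC)c(C)cc1OC(=O)C(C)C
F2 | step 6 | 4-hydroxy-2-iodo-5-methylphenyl 2-methylpropanoate | CC(C)C(=O)Oc1cc(C)c(O)cc1I
F3 | step 6 | 2-iodo-5-methyl-4-[(triisopropylsilyl)oxy]phenyl 2-methylpropanoate | CC(C)C(=O)Oc1cc(C)c(O[Si](C(C)C)(C(C)C)C(C)C)cc1I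
F4 | step 6 | 2-{4-methyl-2-(2-methylpropanoyloxy)-5-[(triisopropylsilyl)oxy]phenyl}prop-2-en-1-yl benzoate | C=C(COC(=O)c1ccccc1)c1cc(O[Si](C(C)C)(C(C)C)C(C)C)c(C)cc1OC(=O)C(C)C
F5 | step 3 | 4-(methoxymethoxy)-3-methylphenyl N,N-diethylcarbamate | CCN(CC)C(=O)Oc1ccc(OCOC)c(C)c1
F6 | step 3 | [2-(diethylcarbamoyloxy)-5-(methoxymethoxy)-4-methylphenyl]lithium | [Li]c1cc(OCOC)c(C)cc1OC(=O)N(CC)CC
F7 | step 3 | 2-iodo-4-(methoxymethoxy)-5-methylphenyl N,N-diethylcarbamate | CCN(CC)C(=O)Oc1cc(C)c(OCOC)cc1I
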